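**Retrosynthetic overview**

- Ring A (numbered C1 OMe, C2 H, C3 arylethyl chain, C4 H, C5 OH, C6 4-hydroxybenzyl) is a resorcinol monomethyl ether with the benzyl CH2 on the carbon between the two oxygens. This is the pattern left when a tetraketide closes by C2-to-C7 aldol and then loses its carboxyl, so a carboxyl is put back on C4 and ring A is traced to a salicylate acetonide (benzodioxinone).
- Late stage: hydrogenolysis of two benzyl ethers ⇐ thermal decarboxylation ⇐ saponification of the benzodioxinone ⇐ O-methylation of its one free phenol.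
- Key disconnection: the ring-A bond between the carboxyl-bearing carbon and the chain-bearing carbon, opened to a diketo-dioxinone that carries the 4-benzyloxybenzyl group on the methine next to the dioxinone (aldol, dehydration, aromatization).
- Diketo-dioxinone ⇐ dianion of a benzylated keto-dioxinone + Weinreb amide of 3-(3-benzyloxyphenyl)propanoic acid; keto-dioxinone ⇐ 2,2,6-trimethyldioxinone by γ-benzylation, then γ-acetylation.
- Ring order: the two outer benzene rings are bought; ring A is the only ring formed.

Key step: step 6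

Remark: the target has no stereocentre and is achiral, so no enantiocontrol is required. Compounds 4 and 10 (one enolizable stereocentre each) and 11 (two) are handled as racemic or diastereomeric mixtures, because these centres become aromatic carbons in step 6. The benzylic bromide is used in place of the chloride because the alkylation must run at −78 °C.

**Step 1**
Reactants: 1 2,2,6-trimethyl-4H-1,3-dioxin-4-one; 2 4-benzyloxybenzyl bromide
Product: 3 6-[2-(4-benzyloxyphenyl)ethyl]-2,2-dimethyl-4H-1,3-dioxin-4-one
Conditions: LDA, THF–DMPU, −78 °C; then 2, −78 → −40 °C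
Reagents that add atoms: none
Why: γ-Alkylation of the lithium dienolate of the dioxinone, in which kinetic deprotonation of the C6 methyl group and SN2 attack of the γ-carbon on the reactive benzylic bromide in a dipolar cosolvent is the established entry to 6-(2-arylethyl)dioxinones; no stereocentre is formed.

**Step 2**
Reactants: 3 6-[2-(4-benzyloxyphenyl)ethyl]-2,2-dimethyl-4H-1,3-dioxin-4-one
Product: 4 6-[1-(4-benzyloxyphenyl)-3-oxobutan-2-yl]-2,2-dimethyl-4H-1,3-dioxin-4-one (racemic)
Conditions: LiHMDS (2.2 equiv), THF, −78 °C; then AcCl (1.05 equiv), −78 °C; aq. NH4Cl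
Reagents that add atoms: acetyl chloride CC(Cl)=O
Why: Claisen-type C-acylation of the γ-lithiated dioxinone dienolate by the acid chloride, with the second equivalent of amide base taking up the doubly activated methine proton of the product so that it does not quench unreacted dienolate; the new stereocentre is formed without control and is erased in step 6.

**Step 3**
Reactants: 5 3-(3-hydroxyphenyl)propanoic acid
Product: 7 3-(3-benzyloxyphenyl)propanoic acid, via dibenzylated ester 6 (not isolated)
Conditions: BnBr (2.3 equiv), K2CO3, DMF, 60 °C; then NaOH, MeOH–H2O, 60 °C; aq. HCl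
Reagents that add atoms: benzyl bromide BrCc1ccccc1; sodium hydroxide [Na+].[OH-]
Why: Williamson benzylation of both the phenoxide and the carboxylate followed by saponification, which cleaves only the benzyl ester and leaves the aryl benzyl ether.

**Step 4**
Reactants: 7 3-(3-benzyloxyphenyl)propanoic acid
Product: 9 3-(3-benzyloxyphenyl)-N-methoxy-N-methylpropanamide, via acyl imidazole 8 (not isolated)
Conditions: CDI, CH2Cl2, rt; then MeNHOMe·HCl, rt
Reagents that add atoms: 1,1'-carbonyldiimidazole O=C(n1ccnc1)n1ccnc1 (imidazolyl group of 8); N,O-dimethylhydroxylamine hydrochloride CNOC.Cl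
Why: Weinreb amide formation by CDI activation of the acid to the acyl imidazole and aminolysis by N,O-dimethylhydroxylamine, a standard sequence that tolerates the benzyl ether.

**Step 5**
Reactants: 4 6-[1-(4-benzyloxyphenyl)-3-oxobutan-2-yl]-2,2-dimethyl-4H-1,3-dioxin-4-one; 9 3-(3-benzyloxyphenyl)-N-methoxy-N-methylpropanamide
Product: 10 6-[1-(4-benzyloxyphenyl)-7-(3-benzyloxyphenyl)-3,5-dioxoheptan-2-yl]-2,2-dimethyl-4H-1,3-dioxin-4-one (racemic, enolized)
Conditions: LDA (2.3 equiv), THF, −78 °C; then 9, −78 → −30 °C; AcOH, aq. NH4Cl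
Reagents that add atoms: none
Why: Acylation of a 1,3-dicarbonyl-type dianion (Hauser–Harris reactivity), which reacts at the last-formed terminal methyl carbanion, and the N-methoxy-N-methyl chelate holds the tetrahedral adduct until work-up so that neither over-addition nor proton transfer from the product occurs.

**Step 6**
Reactants: 10 6-[1-(4-benzyloxyphenyl)-7-(3-benzyloxyphenyl)-3,5-dioxoheptan-2-yl]-2,2-dimethyl-4H-1,3-dioxin-4-one
Product: 12 8-(4-benzyloxybenzyl)-5-[2-(3-benzyloxyphenyl)ethyl]-7-hydroxy-2,2-dimethyl-4H-1,3-benzodioxin-4-one, via aldol adduct 11 (not isolated)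
Conditions: Et3N, CH2Cl2, 0 °C → rt; then HCl/MeOH, rt
Reagents that add atoms: none
Why: Triethylamine equilibrates the enolates of 10, and the productive one is the extended dienolate formed by loss of the methine proton between the dioxinone and the C3 ketone, whose dioxinone α-carbon (C5 of the heterocycle) adds to the C5 ketone of the side chain to give the hydroxy-cyclohexenone 11, after which acid eliminates the tertiary hydroxyl and the C3 ketone enolizes so that ring A becomes aromatic. The closest known reaction type is the base-mediated aldol aromatization of diketo-dioxinones to acetonide-protected resorcylates, including cases with an allyl or prenyl group on the same methine carbon. The one ring closure is a 6-(enolendo)-exo-trig aldol, with the nucleophilic C5=C6 enol-ether π bond of the dioxinone inside the new six-membered ring and the ketone C=O outside it. The two stereocentres of 11 and the one of 10 are transient and vanish on aromatization, so no stereocontrol is needed. The selectivity required is the C2-to-C7 aldol over Claisen-type and pyrone-forming closures; the dioxinone secures it because its carbonyl is a non-electrophilic vinylogous carbonate and its enol oxygen is locked in the acetal, the mild base ionizes only the doubly activated positions, and base is applied before acid so that C–C closure precedes any acid-induced O-cyclization.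

**Step 7**
Reactants: 12 8-(4-benzyloxybenzyl)-5-[2-(3-benzyloxyphenyl)ethyl]-7-hydroxy-2,2-dimethyl-4H-1,3-benzodioxin-4-one
Product: 13 8-(4-benzyloxybenzyl)-5-[2-(3-benzyloxyphenyl)ethyl]-7-methoxy-2,2-dimethyl-4H-1,3-benzodioxin-4-one
Conditions: MeI, K2CO3, acetone, 50 °C
Reagents that add atoms: iodomethane CI
Why: Williamson O-methylation of the only free phenol, the other ring-A oxygen being held in the acetonide, so that the OMe/OH pattern of the target is fixed without a selectivity problem.

**Step 8**
Reactants: 13 8-(4-benzyloxybenzyl)-5-[2-(3-benzyloxyphenyl)ethyl]-7-methoxy-2,2-dimethyl-4H-1,3-benzodioxin-4-one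
Product: 14 3-(4-benzyloxybenzyl)-6-[2-(3-benzyloxyphenyl)ethyl]-2-hydroxy-4-methoxybenzoic acid
Conditions: aq. KOH, DMSO, 80 °C; then 1 M HCl, 0 °C
Reagents that add atoms: potassium hydroxide [K+].[OH-]
Why: Saponification of the benzodioxinone, in which hydroxide adds to the lactone carbonyl and the expelled hemiketal collapses to acetone and the phenoxide; the forcing conditions answer the ortho,ortho-disubstitution, and the benzyl and methyl ethers are inert to base.

**Step 9**
Reactants: 14 3-(4-benzyloxybenzyl)-6-[2-(3-benzyloxyphenyl)ethyl]-2-hydroxy-4-methoxybenzoic acid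
Product: 15 2-(4-benzyloxybenzyl)-5-[2-(3-benzyloxyphenyl)ethyl]-3-methoxyphenol
Conditions: DMF, 130 °C, N2
Reagents that add atoms: none
Why: Thermal protodecarboxylation of a benzoic acid carrying an ortho hydroxyl and a para alkoxy group, which proceeds readily through ipso protonation of the electron-rich ring and loss of CO2, as is typical of β-resorcylic acids.

**Step 10**
Reactants: 15 2-(4-benzyloxybenzyl)-5-[2-(3-benzyloxyphenyl)ethyl]-3-methoxyphenol
Product: 16 2-(4-hydroxybenzyl)-5-[2-(3-hydroxyphenyl)ethyl]-3-methoxyphenol (CNP0112925.0)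
Conditions: H2 (1 atm), 10% Pd/C, EtOAc–MeOH, rt
Reagents that add atoms: none
Why: Catalytic hydrogenolysis of the two aryl benzyl ethers, under which the diarylmethane and bibenzyl C–C bonds and the aryl methyl ether are not cleaved.

**Compound list**

1 | 2,2,6-trimethyl-4H-1,3-dioxin-4-one | CC1=CC(=O)OC(C)(C)O1 | starting material
2 | 4-benzyloxybenzyl bromide | BrCc1ccc(OCc2ccccc2)cc1 | starting material
3 | 6-[2-(4-benzyloxyphenyl)ethyl]-2,2-dimethyl-4H-1,3-dioxin-4-one | CC1(C)OC(=O)C=C(CCc2ccc(OCc3ccccc3)cc2)O1 | intermediate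
4 | 6-[1-(4-benzyloxyphenyl)-3-oxobutan-2-yl]-2,2-dimethyl-4H-1,3-dioxin-4-one (racemic) | CC(=O)C(Cc1ccc(OCc2ccccc2)cc1)C1=CC(=O)OC(C)(C)O1 | intermediate
5 | 3-(3-hydroxyphenyl)propanoic acid | OC(=O)CCc1cccc(O)c1 | starting material
6 | benzyl 3-(3-benzyloxyphenyl)propanoate (not isolated) | O=C(CCc1cccc(OCc2ccccc2)c1)OCc1ccccc1 | intermediate
7 | 3-(3-benzyloxyphenyl)propanoic acid | OC(=O)CCc1cccc(OCc2ccccc2)c1 | intermediate
8 | 1-[3-(3-benzyloxyphenyl)propanoyl]-1H-imidazole (not isolated) | O=C(CCc1cccc(OCc2ccccc2)c1)n1ccnc1 | intermediate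
9 | 3-(3-benzyloxyphenyl)-N-methoxy-N-methylpropanamide | CON(C)C(=O)CCc1cccc(OCc2ccccc2)c1 | intermediate
10 | 6-[1-(4-benzyloxyphenyl)-7-(3-benzyloxyphenyl)-3,5-dioxoheptan-2-yl]-2,2-dimethyl-4H-1,3-dioxin-4-one (racemic) | CC1(C)OC(=O)C=C(O1)C(Cc1ccc(OCc2ccccc2)cc1)C(=O)CC(=O)CCc1cccc(OCc2ccccc2)c1 | intermediate
11 | 8-(4-benzyloxybenzyl)-5-[2-(3-benzyloxyphenyl)ethyl]-5-hydroxy-2,2-dimethyl-5,6-dihydro-4H-1,3-benzodioxine-4,7(8H)-dione (diastereomer mixture; conjugated tautomer drawn; not isolated) | CC1(C)OC(=O)C2=C(O1)C(Cc1ccc(OCc3ccccc3)cc1)C(=O)CC2(O)CCc1cccc(OCc3ccccc3)c1 | intermediate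
12 | 8-(4-benzyloxybenzyl)-5-[2-(3-benzyloxyphenyl)ethyl]-7-hydroxy-2,2-dimethyl-4H-1,3-benzodioxin-4-one | CC1(C)OC(=O)c2c(CCc3cccc(OCc4ccccc4)c3)cc(O)c(Cc3ccc(OCc4ccccc4)cc3)c2O1 | intermediate
13 | 8-(4-benzyloxybenzyl)-5-[2-(3-benzyloxyphenyl)ethyl]-7-methoxy-2,2-dimethyl-4H-1,3-benzodioxin-4-one | CC1(C)OC(=O)c2c(CCc3cccc(OCc4ccccc4)c3)cc(OC)c(Cc3ccc(OCc4ccccc4)cc3)c2O1 | intermediate
14 | 3-(4-benzyloxybenzyl)-6-[2-(3-benzyloxyphenyl)ethyl]-2-hydroxy-4-methoxybenzoic acid | OC(=O)c1c(CCc2cccc(OCc3ccccc3)c2)cc(OC)c(Cc2ccc(OCc3ccccc3)cc2)c1O | intermediate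
15 | 2-(4-benzyloxybenzyl)-5-[2-(3-benzyloxyphenyl)ethyl]-3-methoxyphenol | COc1cc(CCc2cccc(OCc3ccccc3)c2)cc(O)c1Cc1ccc(OCc2ccccc2)cc1 | intermediate
16 | 2-(4-hydroxybenzyl)-5-[2-(3-hydroxyphenyl)ethyl]-3-methoxyphenol | COc1cc(CCc2cccc(O)c2)cc(O)c1Cc1ccc(O)cc1 | target

**Step count and risk**

Total step count: 10. Longest linear sequence: 8 steps (1 → 3 → 4 → 10 → 12 → 13 → 14 → 15 → 16; the arm from 5 through 7 and 9 is equally long).

Steps most likely to fail:

1. Step 2. The γ-carbon of the dienolate of 3 now carries a substituent, so acylation may drift to the enolate oxygen or to the dioxinone α-carbon, or proton transfer from the product may stop the reaction at partial conversion. The fallback sets out from 1 and comes back at 4, and inverts the order of the two C–C bond formations. Compound 1 is first γ-acetylated in its unsubstituted parent form (LiHMDS, THF, −78 °C; AcCl) to give 2,2-dimethyl-6-(2-oxopropyl)-4H-1,3-dioxin-4-one F1. The doubly activated methylene of F1 is then C-benzylated as its soft potassium enolate with one equivalent of 2 (K2CO3, acetone, rt) to give 4. Step 1 is then not needed.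

2. Step 5. Addition of the dianion of 4 to the Weinreb amide may be slower than decay of the dianion (opening of the dioxinone, proton exchange), so that 4 is recovered or degraded. The fallback sets out from 9 and 4 and comes back at 10, and replaces the Claisen acylation by an aldol addition and an oxidation. Compound 9 is reduced with DIBAL-H (THF, −78 °C) to 3-(3-benzyloxyphenyl)propanal F2. The dianion of 4 (LDA, THF, −78 °C) adds to this far more reactive electrophile at its terminal carbon to give 6-[1-(4-benzyloxyphenyl)-7-(3-benzyloxyphenyl)-5-hydroxy-3-oxoheptan-2-yl]-2,2-dimethyl-4H-1,3-dioxin-4-one F3 as a diastereomer mixture. Dess–Martin periodinane (CH2Cl2, rt) then oxidizes the secondary alcohol to the β-diketone 10.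

3. Step 6. The benzyl group on the methine may hinder planarization of the extended dienolate, so that closure is slow and O-cyclization of the diketone enol onto the dioxinone (pyrone formation) or retro-Claisen cleavage of the α-branched β-diketone competes. The fallback sets out from 10 and comes back at 14. It keeps the same ring bond but closes an open-chain triketo ester.
   - Thermolysis of 10 in toluene with excess methanol (110 °C, sealed tube) expels acetone and traps the acylketene as methyl 4-(4-benzyloxybenzyl)-9-(3-benzyloxyphenyl)-3,5,7-trioxononanoate F4.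
   - Mild base (Cs2CO3, MeOH, rt) and then methanolic HCl bring about the C2-to-C7 aldol and aromatization to methyl 3-(4-benzyloxybenzyl)-6-[2-(3-benzyloxyphenyl)ethyl]-2,4-dihydroxybenzoate F5.
   - The 4-hydroxyl, which is not hydrogen-bonded to the ester, is methylated selectively (MeI, 1.05 equiv, K2CO3, acetone, rt) to methyl 3-(4-benzyloxybenzyl)-6-[2-(3-benzyloxyphenyl)ethyl]-2-hydroxy-4-methoxybenzoate F6.
   - Saponification (aq. KOH, DMSO, 80 °C; HCl) gives 14.

**Further compounds**

F1 | step 2 | 2,2-dimethyl-6-(2-oxopropyl)-4H-1,3-dioxin-4-one | CC(=O)CC1=CC(=O)OC(C)(C)O1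
F2 | step 5 | 3-(3-benzyloxyphenyl)propanal | O=CCCc1cccc(OCc2ccccc2)c1
F3 | step 5 | 6-[1-(4-benzyloxyphenyl)-7-(3-benzyloxyphenyl)-5-hydroxy-3-oxoheptan-2-yl]-2,2-dimethyl-4H-1,3-dioxin-4-one (diastereomer mixture) | CC1(C)OC(=O)C=C(O1)C(Cc1ccc(OCc2ccccc2)cc1)C(=O)CC(O)CCc1cccc(OCc2ccccc2)c1
F4 | step 6 | methyl 4-(4-benzyloxybenzyl)-9-(3-benzyloxyphenyl)-3,5,7-trioxononanoate (racemic) | COC(=O)CC(=O)C(Cc1ccc(OCc2ccccc2)cc1)C(=O)CC(=O)CCc1cccc(OCc2ccccc2)c1
F5 | step 6 | methyl 3-(4-benzyloxybenzyl)-6-[2-(3-benzyloxyphenyl)ethyl]-2,4-dihydroxybenzoate | COC(=O)c1c(CCc2cccc(OCc3ccccc3)c2)cc(O)c(Cc2ccc(OCc3ccccc3)cc2)c1O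
F6 | step 6 | methyl 3-(4-benzyloxybenzyl)-6-[2-(3-benzyloxyphenyl)ethyl]-2-hydroxy-4-methoxybenzoate | COC(=O)c1c(CCc2cccc(OCc3ccccc3)c2)cc(OC)c(Cc2ccc(OCc3ccccc3)cc2)c1O
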